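I decided to count half-lives of substrate in each flask and let that count carry the estimate of target.

| flask | substrate | catalyst | temperature | remark | time |
|---|---|---|---|---|---|
| alpha | 20 mM (in portions, 2) | 0.11 mol% | 5 °C | run made earlier; portions every 3.0 min |  |
| eta | 20 mM (in portions, 2) | 0.31 mol% | 16 °C | run made earlier; portions every 3.0 min |  |
| Tuesday's | 20 mM | 0.12 mol% | 0 °C | everything together at the start | 6.0 min |
| Sunday's | 20 mM (in portions, 2) | 0.47 mol% | 20 °C | the portions of substrate follow each other after 3.0 min, the first at the start | 6.0 min |
- alpha (time / min: target / %, substrate / %): 0.500: 2, 49; 2.00: 0, 50; 3.00: 3, 43; 5.00: 5, 93; 6.00: 9, 88; 8.00: 17, 74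
- eta (time / min: target / %, substrate / %): 0.250: 0, 50; 0.833: 1, 43; 1.33: 6, 34; 2.50: 13, 30; 3.00: 19, 24; 4.00: 30, 61

(readings scatter by 2 percentage points)
- the numbers in the tables scatter with a standard deviation of 2 percentage points
- a reading or a percentage of target counts all its forms, free or not
- which of the two ends with the higher amount of target, in percent of the substrate charged ("neither" if they lie within 2 percentage points) (Tuesday's / Sunday's / neither)
- target at the end, in percent of the substrate charged, Tuesday's
- target at the end, in percent of the substrate charged, Sunday's

The catalyst is not consumed in this picture, so I treated substrate loss as pseudo-first-order, with a rate proportional to loading. The last substrate reading of the alpha run, with the portions on average 6.50 min old, gives a rate of 0.0463 min⁻¹. The first portion of the eta run, down to 24% at 3.00 min, gives 0.245 min⁻¹. Per unit of catalyst, eta read 1.87 times alpha's rate, and I spread that factor evenly over the degrees to reach each new flask: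

Sunday's rate = 0.466 min⁻¹
Tuesday's rate = 0.0380 min⁻¹

The quantity I carried is the half-life of substrate in Sunday's, the natural log of 2 over its rate: 1.49 min.

In the first instants of Sunday's, one portion meets the catalyst; the earliest eta reading of target, 0%, tells little about this start, with a scatter of 2 percentage points on each reading. By the second portion at 3.0 min, I counted 2.01 half-lives, so I reckoned that a quarter of the first portion remains. At 6.0 min the two portions have seen 4.03 and 2.01 half-lives:

substrate left = 15.4%

Not everything consumed appears as target. The last eta readings give a share of 0.769, and alpha's give 0.654. My half-life for Tuesday's, 18.2 min, is longer than its 6.0 min, so I reckoned 79.6% of its substrate left. Taking the nearer run for each flask: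

Tuesday's target = 13.3%
Sunday's target = 65.1%

So I expected Sunday's to end higher. The forecast also named Sunday's, with 19% for Tuesday's and 72% for Sunday's, noting that “the target shows a lag”.

The flasks gave 12.3% in Tuesday's and 64.7% in Sunday's, so Sunday's ended higher.

    substrate + catalyst → catalyst + target (k = 58.0 L mol⁻¹ s⁻¹, Ea = 42.0 kJ mol⁻¹)
    substrate → side product A (k = 9.10 × 10⁻⁴ s⁻¹, Ea = 86.0 kJ mol⁻¹)
    target ⇌ isomer of the product (K = 0.550, k = 0.00850 s⁻¹, Ea = 84.0 kJ mol⁻¹, ΔH = −72.0 kJ mol⁻¹)
    substrate + target → side product B (k = 0.0480 L mol⁻¹ s⁻¹, Ea = 62.0 kJ mol⁻¹)
    crystals ⇌ target, rate k5*(cs5 - [target]) while solid is left; crystals form when [target] > cs5 (solubility = 0.570 mM, k = 0.130 s⁻¹)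
    (constants at 20 °C)

Sunday's consumed 79.2% of its substrate and held 64.7% target, a share of 0.817 against my 0.769. Its substrate stood at 20.8% against my 15.4%. A neighbour of Sunday's with 0.12 mol% of catalyst stretches the carried half-life to 5.82 min, which reckons 59.4% substrate left; that flask held 54.4%.

The runs were computed from invented constants; the scatter is artificial.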